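**Plan**

1. Eudesmane numbering is used: ring A = C1–C5 and C10, ring B = C5–C10, C14 = methyl on C10, C15 = methyl on C4, isopropyl on C7. The target is the (E)-p-coumarate of eudesm-3-en-6β-ol (5α-H, 7β-isopropyl, 10β-methyl).
2. Retrosynthetic cuts, in order: the aryl O–Si bond; the ester C(=O)–Cα bond, giving a C6–O–C(=O)–imidazole half and an (E)-styryl–magnesium half; the C5–H bond together with the C3=C4 alkene, back to a Δ4-3β-allylic alcohol; the C6–O bond, back to a Δ4-3-ketone; the C4=C5 and C1–C10 bonds of ring A (Robinson annulation).
3. Forward: ring B is bought as (+)-dihydrocarvone and ring A is annulated with ethyl vinyl ketone. The isopropenyl group is then saturated, O6 is introduced, and the C3 oxygen is spent in a reductive 1,3-transposition. O6 is capped with one carbonyl carbon and the two halves are joined last.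
4. Stereochemistry: C7 is bought. C10 comes from the auxiliary-controlled Michael step, C6 from axial β attack on the 3,5-dienyl acetate, and the transient C3 centre from axial hydride delivery. C5 comes from suprafacial hydrogen transfer of the 3α-diazene, so C3 relays to C5.
5. Feature that makes the key event possible: O6 is axial on ring B, syn-diaxial to C14 and flanked by C5 (next to C15) and C7 (isopropyl). The ester carbonyl carbon lies two bonds outside this pocket and its other neighbour is an sp2 carbon of an (E)-alkene. O6 therefore only has to accept a one-carbon reagent, and the large cinnamoyl part is attached by C–C bond formation at the unhindered carbonyl carbon.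

Key step: step 10

Remark: commercial (+)-dihydrocarvone is taken as the usual mixture of C2 epimers with uniform (5R) configuration; C2 is planarised in step 1, so the mixture is used as such (drawn as the 2R,5R isomer).

**Route**

Step 1
Reactants: 1 (+)-dihydrocarvone; 2 (R)-(+)-1-phenylethylamine; 3 ethyl vinyl ketone
Product: 6 (2S,5R)-2-methyl-2-(3-oxopentyl)-5-(prop-1-en-2-yl)cyclohexan-1-one, via dihydrocarvone imine 4 (not isolated), via Michael adduct imine 5 (not isolated)
Conditions: (i) 2, TsOH (cat.), toluene, reflux, Dean–Stark; (ii) 3, THF, 40 °C; (iii) 10% aq. AcOH, rt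
Reagents that add atoms: water, O
Why: d'Angelo asymmetric Michael reaction, in which the more substituted secondary enamine tautomer of imine 4 adds to the enone through a compact aza-ene-like transition state on the face opposite to the phenyl group of the (R)-auxiliary, which should override the weak bias of the remote C5 substituent and set the quaternary centre (future C10) with methyl cis to isopropenyl before aqueous acid hydrolyses the imine.

Step 2
Reactants: 6 (2S,5R)-2-methyl-2-(3-oxopentyl)-5-(prop-1-en-2-yl)cyclohexan-1-one
Product: 7 (+)-α-cyperone (eudesma-4,11-dien-3-one)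
Conditions: NaOMe (0.3 equiv), MeOH, rt → 50 °C
Reagents that add atoms: none
Why: Intramolecular aldol condensation (second stage of the Robinson annulation) of the ethyl ketone methylene onto the ring carbonyl should close ring A as the conjugated tetrasubstituted enone, with no stereocentre formed or touched (C10 is quaternary, C7 is not enolisable).

Step 3
Reactants: 7 (+)-α-cyperone
Product: 8 eudesm-4-en-3-one (11,12-dihydro-α-cyperone)
Conditions: H2 (1 atm), RhCl(PPh3)3 (5 mol%), benzene/EtOH, rt
Reagents that add atoms: none
Why: Homogeneous hydrogenation with Wilkinson's catalyst should reduce the unhindered 1,1-disubstituted isopropenyl alkene and leave the tetrasubstituted conjugated C4=C5 bond untouched, with no stereocentre created.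

Step 4
Reactants: 8 eudesm-4-en-3-one
Product: 9 eudesma-3,5-dien-3-yl acetate
Conditions: isopropenyl acetate, TsOH·H2O (cat.), reflux
Reagents that add atoms: isopropenyl acetate, CC(=C)OC(C)=O
Why: Acid-catalysed thermodynamic enol acetylation of a Δ4-3-ketone should give the heteroannular 3,5-dienyl acetate, which makes C6 the nucleophilic terminus of the dienol system, with no stereocentre created.

Step 5
Reactants: 9 eudesma-3,5-dien-3-yl acetate
Product: 10 6β-hydroxyeudesm-4-en-3-one
Conditions: mCPBA (1.1 equiv), 1,4-dioxane/H2O (phosphate buffer), 0 °C → rt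
Reagents that add atoms: mCPBA (3-chloroperbenzoic acid), O=C(OO)c1cccc(Cl)c1
Why: Vinylogous Rubottom-type oxidation in which the peracid delivers oxygen to C6 along the axial (β) trajectory that keeps overlap with the forming enone, as in the 6β-hydroxylation of steroidal 3,5-dienyl acetates, the axial 6β-alcohol also avoiding allylic 1,3-strain with C15, while the acetyl group is lost as acetic acid in the aqueous medium.

Step 6
Reactants: 10 6β-hydroxyeudesm-4-en-3-one
Product: 11 eudesm-4-ene-3β,6β-diol
Conditions: NaBH4, CeCl3·7H2O, MeOH, −20 °C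
Reagents that add atoms: none
Why: Luche 1,2-reduction in which hydride should add to C3 axially from the α face of the half-chair enone (away from the 10β-methyl and the 6β-hydroxyl) to give the pseudo-equatorial 3β-alcohol, the configuration that the next step translates into 5α-H.

Step 7
Reactants: 11 eudesm-4-ene-3β,6β-diol
Product: 14 eudesm-3-en-6β-ol, via sulfonylhydrazine adduct 12 (not isolated), via allylic diazene 13 (not isolated)
Conditions: PPh3, DEAD, 2-nitrobenzenesulfonyl hydrazide (NBSH), N-methylmorpholine, −30 °C → rt
Reagents that add atoms: none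
Why: Myers reductive 1,3-transposition in which Mitsunobu displacement of the unhindered 3β-hydroxyl by the sulfonamide nitrogen proceeds with inversion (the axial, crowded 6β-hydroxyl should not react), sulfinic acid is lost on warming and the 3α-diazene transfers hydrogen suprafacially to the α face of C5 with loss of N2, which sets the trans ring fusion and moves the alkene to C3=C4.

Step 8
Reactants: 14 eudesm-3-en-6β-ol
Product: 15 eudesm-3-en-6β-yl 1H-imidazole-1-carboxylate
Conditions: CDI (3 equiv), KOH (cat.), toluene, 60 °C
Reagents that add atoms: 1,1'-carbonyldiimidazole, O=C(n1ccnc1)n1ccnc1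
Why: Acyl transfer from 1,1'-carbonyldiimidazole, a small planar electrophile that can reach the axial hydroxyl, should give the stable alkoxycarbonyl imidazole with retention at C6 because the C6–O bond is not touched.

Step 9
Reactants: 16 4-(tert-butyldimethylsilyloxy)benzaldehyde
Product: 17 (E)-tert-butyl[4-(2-iodoethenyl)phenoxy]dimethylsilane
Conditions: CrCl2 (6 equiv), CHI3 (2 equiv), THF/dioxane, 0 °C → rt
Reagents that add atoms: iodoform, IC(I)I
Why: Takai olefination in which the geminal dichromium species from iodoform adds to the aldehyde and eliminates to give the (E)-alkenyl iodide selectively, so the alkene geometry of the target is fixed here and no stereocentre is involved.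

Step 10
Reactants: 15 eudesm-3-en-6β-yl 1H-imidazole-1-carboxylate; 17 (E)-tert-butyl[4-(2-iodoethenyl)phenoxy]dimethylsilane
Product: 20 eudesm-3-en-6β-yl (E)-3-[4-(tert-butyldimethylsilyloxy)phenyl]prop-2-enoate, via alkenyllithium 18 (not isolated), via alkenylmagnesium bromide 19 (not isolated)
Conditions: 17 (1.3 equiv), t-BuLi (2.6 equiv), Et2O, −78 °C; MgBr2·OEt2 (1.4 equiv), −78 → 0 °C; added to 15 in THF, 0 °C → rt; aq. NH4Cl
Reagents that add atoms: none
Why: Iodine–lithium exchange on 17 gives the (E)-alkenyllithium 18 with retention, MgBr2 converts it into the less basic alkenylmagnesium bromide 19, and this adds to the carbonyl carbon of 15 (activated by coordination of magnesium to N3 of the imidazole), after which the tetrahedral intermediate collapses with loss of imidazolide, so that the C(=O)–Cα bond is formed while the C6–O bond is never touched. The closest known reaction type is the preparation of esters from Grignard reagents and alkyl 1H-imidazole-1-carboxylates, a C-acylation with a carbonic acid derivative. No ring is closed and no stereocentre is created; C5, C6, C7 and C10 are spectators, and the (E)-geometry is carried over because alkenyllithium and alkenylmagnesium species are configurationally stable at these temperatures. The step needs mono-addition and chemoselectivity: the imidazolide is far more electrophilic than the conjugated ester that is formed, which in addition sits under the axial pocket of C14, C15 and the isopropyl group, and the trisubstituted C3=C4 alkene is inert to the organometallic. The reacting carbon is two bonds away from the hindered axial C6, which is why this union should succeed where direct O-acylation with a bulky cinnamoyl donor is expected to be slow.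

Step 11
Reactants: 20 eudesm-3-en-6β-yl (E)-3-[4-(tert-butyldimethylsilyloxy)phenyl]prop-2-enoate
Product: 21 eudesm-3-en-6β-yl (E)-3-(4-hydroxyphenyl)prop-2-enoate (target)
Conditions: TBAF (1.1 equiv), AcOH (1.2 equiv), THF, 0 °C
Reagents that add atoms: none
Why: Fluoride-mediated cleavage of the aryl silyl ether (strong Si–F bond, phenoxide leaving group) under buffered conditions should leave the hindered conjugated ester, the alkene geometry and all stereocentres untouched.

**Compound list**

1 | (+)-dihydrocarvone, (2R,5R)-2-methyl-5-(prop-1-en-2-yl)cyclohexan-1-one | C[C@@H]1CC[C@@H](C(C)=C)CC1=O | starting material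
2 | (R)-(+)-1-phenylethylamine | C[C@@H](N)c1ccccc1 | starting material
3 | ethyl vinyl ketone (pent-1-en-3-one) | CCC(=O)C=C | starting material
4 | N-[(1R)-1-phenylethyl] imine of dihydrocarvone (C2 epimers) | CC1CC[C@@H](C(C)=C)CC1=N[C@H](C)c1ccccc1 | intermediate
5 | N-[(1R)-1-phenylethyl] imine of (2S,5R)-2-methyl-2-(3-oxopentyl)-5-(prop-1-en-2-yl)cyclohexanone | CCC(=O)CC[C@]1(C)CC[C@@H](C(C)=C)CC1=N[C@H](C)c1ccccc1 | intermediate
6 | (2S,5R)-2-methyl-2-(3-oxopentyl)-5-(prop-1-en-2-yl)cyclohexan-1-one | CCC(=O)CC[C@]1(C)CC[C@@H](C(C)=C)CC1=O | intermediate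
7 | (+)-α-cyperone, (4aS,7R)-1,4a-dimethyl-7-(prop-1-en-2-yl)-4,4a,5,6,7,8-hexahydronaphthalen-2(3H)-one | CC1=C2C[C@H](C(C)=C)CC[C@@]2(C)CCC1=O | intermediate
8 | eudesm-4-en-3-one, (4aS,7R)-1,4a-dimethyl-7-(propan-2-yl)-4,4a,5,6,7,8-hexahydronaphthalen-2(3H)-one | CC1=C2C[C@H](C(C)C)CC[C@@]2(C)CCC1=O | intermediate
9 | eudesma-3,5-dien-3-yl acetate (7β-isopropyl, 10β-methyl) | CC(=O)OC1=C(C)C2=C[C@H](C(C)C)CC[C@@]2(C)CC1 | intermediate
10 | 6β-hydroxyeudesm-4-en-3-one | CC1=C2[C@H](O)[C@H](C(C)C)CC[C@@]2(C)CCC1=O | intermediate
11 | eudesm-4-ene-3β,6β-diol | CC1=C2[C@H](O)[C@H](C(C)C)CC[C@@]2(C)CC[C@@H]1O | intermediate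
12 | N-(6β-hydroxyeudesm-4-en-3α-yl)-2-nitrobenzenesulfonohydrazide (alkylated on the sulfonamide nitrogen) | CC1=C2[C@H](O)[C@H](C(C)C)CC[C@@]2(C)CC[C@H]1N(N)S(=O)(=O)c1ccccc1[N+](=O)[O-] | intermediate
13 | (6β-hydroxyeudesm-4-en-3α-yl)diazene | CC1=C2[C@H](O)[C@H](C(C)C)CC[C@@]2(C)CC[C@H]1N=N | intermediate
14 | eudesm-3-en-6β-ol, (1R,2S,4aR,8aR)-4a,8-dimethyl-2-(propan-2-yl)-1,2,3,4,4a,5,6,8a-octahydronaphthalen-1-ol | CC1=CCC[C@]2(C)CC[C@@H](C(C)C)[C@@H](O)[C@@H]12 | intermediate
15 | eudesm-3-en-6β-yl 1H-imidazole-1-carboxylate | CC1=CCC[C@]2(C)CC[C@@H](C(C)C)[C@@H](OC(=O)n3ccnc3)[C@@H]12 | intermediate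
16 | 4-(tert-butyldimethylsilyloxy)benzaldehyde | CC(C)(C)[Si](C)(C)Oc1ccc(C=O)cc1 | starting material
17 | (E)-tert-butyl[4-(2-iodoethenyl)phenoxy]dimethylsilane | CC(C)(C)[Si](C)(C)Oc1ccc(/C=C/I)cc1 | intermediate
18 | (E)-2-[4-(tert-butyldimethylsilyloxy)phenyl]ethenyllithium | CC(C)(C)[Si](C)(C)Oc1ccc(/C=C/[Li])cc1 | intermediate
19 | (E)-2-[4-(tert-butyldimethylsilyloxy)phenyl]ethenylmagnesium bromide | CC(C)(C)[Si](C)(C)Oc1ccc(/C=C/[Mg]Br)cc1 | intermediate
20 | eudesm-3-en-6β-yl (E)-3-[4-(tert-butyldimethylsilyloxy)phenyl]prop-2-enoate | CC1=CCC[C@]2(C)CC[C@@H](C(C)C)[C@@H](OC(=O)/C=C/c3ccc(O[Si](C)(C)C(C)(C)C)cc3)[C@@H]12 | intermediate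
21 | (1R,2S,4aR,8aR)-4a,8-dimethyl-2-(propan-2-yl)-1,2,3,4,4a,5,6,8a-octahydronaphthalen-1-yl (2E)-3-(4-hydroxyphenyl)prop-2-enoate | CC1=CCC[C@]2(C)CC[C@@H](C(C)C)[C@@H](OC(=O)/C=C/c3ccc(O)cc3)[C@@H]12 | target

**Step count and risks**

Total step count: 11. Longest linear sequence: 10 steps (steps 1–8, 10 and 11); step 9 is a one-step branch.

Steps most likely to fail:

Step 7. What may go wrong: competing activation of the 6β-hydroxyl, or elimination of the activated allylic alcohol to a diene instead of substitution, so that the hydrogen is not delivered to C5. The fallback replaces the sigmatropic diazene route by a palladium π-allyl hydrogenolysis and sets out from 11. Selective formylation of the equatorial 3β-hydroxyl (acetic formic anhydride, pyridine, −20 °C) should give 6β-hydroxyeudesm-4-en-3β-yl formate F1. Treatment with Pd(OAc)2 and PBu3 in dioxane (Tsuji-type hydrogenolysis of allylic formates) should ionise the formate anti, on the α face. Decarboxylation then gives a palladium hydride, which is transferred to the more substituted allyl terminus C5 on the α face. This gives the trans-fused Δ3 alkene and comes back to the route at 14.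

Step 5. What may go wrong: poor facial selectivity at C6, attack at C4 instead of C6, or over-oxidation.

Step 10. What may go wrong: incomplete halogen–metal exchange, erosion of the alkene geometry, or further addition of the alkenyl metal to the ester that is formed. The fallback forms the ester by O-acylation instead of C-acylation and sets out from 14. Commercial (E)-4-acetoxycinnamic acid (CC(=O)Oc1ccc(/C=C/C(=O)O)cc1) is activated with 2,4,6-trichlorobenzoyl chloride and Et3N, then combined with 14 and DMAP in toluene at 80 °C (Yamaguchi esterification). This should give eudesm-3-en-6β-yl (E)-3-(4-acetoxyphenyl)prop-2-enoate F2. Mild methanolysis of the aryl acetate (K2CO3, MeOH, 0 °C) comes back to the route at 21.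

Further compounds
F1 | step 7 | 6β-hydroxyeudesm-4-en-3β-yl formate | CC1=C2[C@H](O)[C@H](C(C)C)CC[C@@]2(C)CC[C@@H]1OC=O
F2 | step 10 | eudesm-3-en-6β-yl (E)-3-(4-acetoxyphenyl)prop-2-enoate | CC1=CCC[C@]2(C)CC[C@@H](C(C)C)[C@@H](OC(=O)/C=C/c3ccc(OC(C)=O)cc3)[C@@H]12
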